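**Retrosynthetic overview**

1. Feature: in the chroman-4-one, C3 is bonded to the carbonyl carbon C4 and to C1' of ring B, and the neighbouring C2' carries a hydroxyl. C3 can therefore be the exocyclic carbon of a ring B ortho-quinone methide, and C4 the acyl anion of a ring A salicylaldehyde ether.
2. Key disconnection C3–C4: a chiral triazolium carbene turns the ring A aldehyde into an acyl anion equivalent that adds to the fluoride-released quinone methide. This closes ring C last (rings A and B are bought as benzaldehydes) and sets C3.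
3. The cyclisation precursor is a racemic benzylic acetate with a C2' silyl ether. It comes from the ring B aryl oxirane (sulfonium ylide on the aldehyde), opened at CH2 by the ring A phenol (O1–C2 bond), then acetylated.
4. The ring B aldehyde comes from 2,3,4-trihydroxybenzaldehyde: O4' prenylation, O3' MOM ether, aromatic Claisen rearrangement to C5' (1,1-dimethylallyl group), O4' methylation, O2' silylation.
5. Last step: acid removal of the two MOM ethers.

Key step: step 10

Assumption: the sense of induction of the aminoindanol-derived salt (5aS,10bR)-2-(pentafluorophenyl)-5a,10b-dihydro-4H,6H-indeno[2,1-b][1,2,4]triazolo[4,3-d][1,4]oxazin-2-ium tetrafluoroborate cannot be predicted with certainty for this substrate; it is taken to give (3R), and its commercially available enantiomer would be used if a trial shows the opposite sense.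

**Route**

Step 1
Reactants: 1 2,3,4-trihydroxybenzaldehyde; 2 prenyl bromide (1-bromo-3-methylbut-2-ene)
Product: 3 2,3-dihydroxy-4-[(3-methylbut-2-en-1-yl)oxy]benzaldehyde
Conditions: 2 (1.05 equiv), NaHCO3, DMF, 40 °C
Reagents that add atoms: none
Why: Williamson etherification in which the weak base ionises only the most acidic phenol, the 4-OH para to the formyl group, while the 2-OH is held in a hydrogen bond to the aldehyde and the 3-OH is the least acidic, so mono-O-prenylation at O4 should dominate.

Step 2
Reactants: 3 2,3-dihydroxy-4-[(3-methylbut-2-en-1-yl)oxy]benzaldehyde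
Product: 4 2-hydroxy-3-(methoxymethoxy)-4-[(3-methylbut-2-en-1-yl)oxy]benzaldehyde
Conditions: NaH (2.2 equiv), DMF, 0 °C; MOMCl (1.0 equiv), 0 °C → rt; aq NH4Cl
Reagents that add atoms: chloromethyl methyl ether (MOMCl), COCCl
Why: Regioselective O-alkylation of a catecholate dianion, in which the 2-oxide is delocalised into and chelated by the formyl group so that the more basic 3-oxide should take up the single equivalent of MOMCl.

Step 3
Reactants: 4 2-hydroxy-3-(methoxymethoxy)-4-[(3-methylbut-2-en-1-yl)oxy]benzaldehyde
Product: 6 2,4-dihydroxy-3-(methoxymethoxy)-5-(2-methylbut-3-en-2-yl)benzaldehyde, via cyclohexadienone 5 (not isolated)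
Conditions: PhNEt2, 190 °C, sealed tube, argon
Reagents that add atoms: none
Why: Aromatic Claisen rearrangement ([3,3]-sigmatropic shift) in which the prenyl group can only move to C5, the one free ortho position, with allylic inversion to the 1,1-dimethylallyl group, tautomerisation of dienone 5 restoring the arene and the basic amine solvent suppressing acid-catalysed closure of the new phenol onto the alkene.

Step 4
Reactants: 6 2,4-dihydroxy-3-(methoxymethoxy)-5-(2-methylbut-3-en-2-yl)benzaldehyde
Product: 7 2-hydroxy-4-methoxy-3-(methoxymethoxy)-5-(2-methylbut-3-en-2-yl)benzaldehyde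
Conditions: MeI (1.1 equiv), K2CO3, acetone, rt
Reagents that add atoms: iodomethane, CI
Why: Williamson methylation in which the 4-OH para to the aldehyde is more acidic and, as its phenoxide, more nucleophilic than the chelated 2-OH, so one equivalent of MeI in acetone should methylate O4 only.

Step 5
Reactants: 7 2-hydroxy-4-methoxy-3-(methoxymethoxy)-5-(2-methylbut-3-en-2-yl)benzaldehyde
Product: 8 4-methoxy-3-(methoxymethoxy)-5-(2-methylbut-3-en-2-yl)-2-[(triisopropylsilyl)oxy]benzaldehyde
Conditions: TIPSCl, imidazole, DMAP (cat.), DMF, rt → 40 °C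
Reagents that add atoms: triisopropylsilyl chloride, CC(C)[Si](Cl)(C(C)C)C(C)C
Why: Silylation of the remaining phenol, the triisopropylsilyl group being chosen over a smaller silyl group because it should resist base and O-to-O migration to a neighbouring benzylic alkoxide in steps 6 to 9 while still being cleaved by fluoride.

Step 6
Reactants: 8 4-methoxy-3-(methoxymethoxy)-5-(2-methylbut-3-en-2-yl)-2-[(triisopropylsilyl)oxy]benzaldehyde
Product: 9 rac-2-{4-methoxy-3-(methoxymethoxy)-5-(2-methylbut-3-en-2-yl)-2-[(triisopropylsilyl)oxy]phenyl}oxirane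
Conditions: Me3S+ I−, NaH, DMSO/THF, 0 °C → rt; crude product filtered through basic alumina and used at once
Reagents that add atoms: trimethylsulfonium iodide, C[S+](C)C.[I-]
Why: Corey–Chaykovsky epoxidation, in which dimethylsulfonium methylide adds to the aldehyde and the betaine closes to the racemic terminal epoxide under basic conditions that the acid-labile, electron-rich aryl oxirane tolerates.

Step 7
Reactants: 10 2,4-dihydroxybenzaldehyde
Product: 11 2-hydroxy-4-(methoxymethoxy)benzaldehyde
Conditions: MOMCl (1.05 equiv), K2CO3, acetone, 0 °C → rt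
Reagents that add atoms: chloromethyl methyl ether (MOMCl), COCCl
Why: Selective O-alkylation of the 4-OH, the 2-OH being deactivated by its hydrogen bond to the formyl group.

Step 8
Reactants: 9 rac-2-{4-methoxy-3-(methoxymethoxy)-5-(2-methylbut-3-en-2-yl)-2-[(triisopropylsilyl)oxy]phenyl}oxirane; 11 2-hydroxy-4-(methoxymethoxy)benzaldehyde
Product: 12 rac-2-(2-hydroxy-2-{4-methoxy-3-(methoxymethoxy)-5-(2-methylbut-3-en-2-yl)-2-[(triisopropylsilyl)oxy]phenyl}ethoxy)-4-(methoxymethoxy)benzaldehyde
Conditions: 11 (1.5 equiv), Cs2CO3 (0.2 equiv), DMF, 60–70 °C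
Reagents that add atoms: none
Why: Base-catalysed SN2 opening of a monosubstituted aryl epoxide by a phenoxide, which without acid activation should attack the unhindered CH2 terminus and not the benzylic carbon shielded by the ortho silyloxy group, the excess phenol protonating the new alkoxide at once so that silyl migration is not expected.

Step 9
Reactants: 12 rac-2-(2-hydroxy-2-{4-methoxy-3-(methoxymethoxy)-5-(2-methylbut-3-en-2-yl)-2-[(triisopropylsilyl)oxy]phenyl}ethoxy)-4-(methoxymethoxy)benzaldehyde
Product: 13 rac-2-[2-formyl-5-(methoxymethoxy)phenoxy]-1-{4-methoxy-3-(methoxymethoxy)-5-(2-methylbut-3-en-2-yl)-2-[(triisopropylsilyl)oxy]phenyl}ethyl acetate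
Conditions: Ac2O, pyridine, DMAP (cat.), CH2Cl2, 0 °C → rt
Reagents that add atoms: acetic anhydride, CC(=O)OC(C)=O
Why: DMAP-catalysed acetylation of the secondary benzylic alcohol, whose configuration is of no consequence because this carbon becomes planar in step 10.

Step 10
Reactants: 13 rac-2-[2-formyl-5-(methoxymethoxy)phenoxy]-1-{4-methoxy-3-(methoxymethoxy)-5-(2-methylbut-3-en-2-yl)-2-[(triisopropylsilyl)oxy]phenyl}ethyl acetate
Product: 15 (3R)-3-[2-hydroxy-4-methoxy-3-(methoxymethoxy)-5-(2-methylbut-3-en-2-yl)phenyl]-7-(methoxymethoxy)chroman-4-one, via ortho-quinone methide 14 (not isolated)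
Conditions: (5aS,10bR)-N-pentafluorophenyl aminoindanol triazolium tetrafluoroborate (20 mol%), CsF (1.5 equiv), 18-crown-6, 4 Å MS, THF/MeCN, −20 → 0 °C, slow addition of 13; pH 7 buffer at 0 °C
Reagents that add atoms: none
Why: Proposed new method: fluoride cleaves the aryl silyl ether and, with the acetate set free, deprotonates the triazolium salt; the C2' phenoxide expels the benzylic acetate (helped by the para C4' methoxy group) to give quinone methide 14, so both enantiomers of 13 converge on one planar intermediate, while the carbene adds to the ring A aldehyde to form the enaminol whose nucleophilic carbon C4 attacks the exocyclic methide carbon C3, rearomatising ring B before the adduct collapses to the ketone and the free carbene. The closest known reaction types are the azolium-carbene-catalysed intermolecular addition of aldehyde acyl anion equivalents to fluoride-generated ortho-quinone methides, which gives alpha-aryl ketones, and the intramolecular Stetter reaction of salicylaldehyde ethers that closes chroman-4-ones; the tethered, enantioselective combination is what is new. Ring C closes by a 6-exo-trig conjugate addition, the C3=C1' bond lying outside the forming ring. The C3 stereocentre is set in the C–C bond-forming step by the chiral aminoindanol-derived carbene, which shields one face of the enaminol so that the planar methide carbon is attacked from one face, the (3R) series being fixed by the choice of catalyst enantiomer. The step needs intramolecular 1,4-addition to outrun dimerisation or 1,5-hydrogen shift of the quinone methide and benzoin coupling, which the short tether, the slow fluoride-limited release of 14 and its stabilisation by the para methoxy group should secure, and it needs the alpha-aryl ketone not to enolise, which the weakly basic fluoride/acetate medium at low temperature should secure.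

Step 11
Reactants: 15 (3R)-3-[2-hydroxy-4-methoxy-3-(methoxymethoxy)-5-(2-methylbut-3-en-2-yl)phenyl]-7-(methoxymethoxy)chroman-4-one
Product: 16 (3R)-3-[2,3-dihydroxy-4-methoxy-5-(2-methylbut-3-en-2-yl)phenyl]-7-hydroxychroman-4-one (target)
Conditions: dilute HCl, MeOH, rt
Reagents that add atoms: none
Why: Acid-catalysed transacetalisation of both aryl MOM ethers to methanol, under which C3–H should not enolise appreciably at room temperature and, C4' being a methyl ether, no phenol stands ortho to the 1,1-dimethylallyl group to cyclise onto it.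

**Compound list**

1 | 2,3,4-trihydroxybenzaldehyde | O=Cc1ccc(O)c(O)c1O | starting material
2 | prenyl bromide (1-bromo-3-methylbut-2-ene) | CC(C)=CCBr | starting material
3 | 2,3-dihydroxy-4-[(3-methylbut-2-en-1-yl)oxy]benzaldehyde | O=Cc1ccc(OCC=C(C)C)c(O)c1O | intermediate
4 | 2-hydroxy-3-(methoxymethoxy)-4-[(3-methylbut-2-en-1-yl)oxy]benzaldehyde | O=Cc1ccc(OCC=C(C)C)c(OCOC)c1O | intermediate
5 | 6-hydroxy-5-(methoxymethoxy)-3-(2-methylbut-3-en-2-yl)-4-oxocyclohexa-1,5-diene-1-carbaldehyde (racemic Claisen dienone) | O=CC1=CC(C(C)(C)C=C)C(=O)C(OCOC)=C1O | intermediate (not isolated)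
6 | 2,4-dihydroxy-3-(methoxymethoxy)-5-(2-methylbut-3-en-2-yl)benzaldehyde | O=Cc1cc(C(C)(C)C=C)c(O)c(OCOC)c1O | intermediate
7 | 2-hydroxy-4-methoxy-3-(methoxymethoxy)-5-(2-methylbut-3-en-2-yl)benzaldehyde | O=Cc1cc(C(C)(C)C=C)c(OC)c(OCOC)c1O | intermediate
8 | 4-methoxy-3-(methoxymethoxy)-5-(2-methylbut-3-en-2-yl)-2-[(triisopropylsilyl)oxy]benzaldehyde | O=Cc1cc(C(C)(C)C=C)c(OC)c(OCOC)c1O[Si](C(C)C)(C(C)C)C(C)C | intermediate
9 | rac-2-{4-methoxy-3-(methoxymethoxy)-5-(2-methylbut-3-en-2-yl)-2-[(triisopropylsilyl)oxy]phenyl}oxirane | C=CC(C)(C)c1cc(C2CO2)c(O[Si](C(C)C)(C(C)C)C(C)C)c(OCOC)c1OC | intermediate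
10 | 2,4-dihydroxybenzaldehyde | O=Cc1ccc(O)cc1O | starting material
11 | 2-hydroxy-4-(methoxymethoxy)benzaldehyde | O=Cc1ccc(OCOC)cc1O | intermediate
12 | rac-2-(2-hydroxy-2-{4-methoxy-3-(methoxymethoxy)-5-(2-methylbut-3-en-2-yl)-2-[(triisopropylsilyl)oxy]phenyl}ethoxy)-4-(methoxymethoxy)benzaldehyde | C=CC(C)(C)c1cc(C(O)COc2cc(OCOC)ccc2C=O)c(O[Si](C(C)C)(C(C)C)C(C)C)c(OCOC)c1OC | intermediate
13 | rac-2-[2-formyl-5-(methoxymethoxy)phenoxy]-1-{4-methoxy-3-(methoxymethoxy)-5-(2-methylbut-3-en-2-yl)-2-[(triisopropylsilyl)oxy]phenyl}ethyl acetate | C=CC(C)(C)c1cc(C(OC(C)=O)COc2cc(OCOC)ccc2C=O)c(O[Si](C(C)C)(C(C)C)C(C)C)c(OCOC)c1OC | intermediate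
14 | 2-{2-[4-methoxy-5-(methoxymethoxy)-3-(2-methylbut-3-en-2-yl)-6-oxocyclohexa-2,4-dien-1-ylidene]ethoxy}-4-(methoxymethoxy)benzaldehyde (ring B ortho-quinone methide, alkene geometry not fixed) | C=CC(C)(C)C1=CC(=CCOc2cc(OCOC)ccc2C=O)C(=O)C(OCOC)=C1OC | intermediate (not isolated)
15 | (3R)-3-[2-hydroxy-4-methoxy-3-(methoxymethoxy)-5-(2-methylbut-3-en-2-yl)phenyl]-7-(methoxymethoxy)chroman-4-one | C=CC(C)(C)c1cc([C@@H]2COc3cc(OCOC)ccc3C2=O)c(O)c(OCOC)c1OC | intermediate
16 | (3R)-3-[2,3-dihydroxy-4-methoxy-5-(2-methylbut-3-en-2-yl)phenyl]-7-hydroxychroman-4-one | C=CC(C)(C)c1cc([C@@H]2COc3cc(O)ccc3C2=O)c(O)c(O)c1OC | target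

**Step count**

Total: 11 steps. Longest linear sequence: 10 steps (steps 1 to 6 and 8 to 11); step 7 is the one-step side branch for ring A.

**Steps most likely to fail**

Step 10 (Proposed new method). The quinone methide may tautomerise by 1,5-hydrogen shift or oligomerise faster than the tethered acyl anion adds, the attack may show poor facial selectivity, or the alpha-aryl ketone may racemise in the basic medium. The fallback uses known chemistry, sets out from 12 and returns at 15.
- Oxidation of 12 with Dess–Martin periodinane (NaHCO3, CH2Cl2) should give the keto aldehyde 2-(2-{4-methoxy-3-(methoxymethoxy)-5-(2-methylbut-3-en-2-yl)-2-[(triisopropylsilyl)oxy]phenyl}-2-oxoethoxy)-4-(methoxymethoxy)benzaldehyde F1.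
- An achiral triazolium carbene (cat., with Et3N) should close F1 by the known intramolecular crossed aldehyde–ketone benzoin reaction to the racemic 3-hydroxy-3-arylchroman-4-one F2.
- Dehydration of F2 with Burgess reagent in toluene should give the isoflavone F3.
- Asymmetric transfer hydrogenation of F3 with RuCl(p-cymene)[(R,R)-TsDPEN] in HCO2H/Et3N reduces the C2=C3 bond and then the ketone under dynamic kinetic resolution of the labile C3 centre. It should give the cis-(3R,4R)-isoflavan-4-ol F4; the catalyst enantiomer is chosen for the (4R) alcohol.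
- Oxidation of F4 with Dess–Martin periodinane buffered with NaHCO3 should return the ketone without touching C3, giving the (3R)-2'-O-triisopropylsilyl isoflavanone F5.
- Desilylation of F5 with TBAF/AcOH in THF at −20 °C should give 15.

Step 8. The phenoxide may attack the benzylic carbon instead of the CH2 terminus, the silyl group may migrate from O2' to the new benzylic alkoxide, or the epoxide may rearrange to the arylacetaldehyde before it is opened. The fallback sets out from 9 and returns at 13, and it reverses the order of the two C–O bond formations so that regiochemistry follows the electronic bias and no alkoxide is formed.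
- Opening of 9 with acetic acid (CH2Cl2, 0 °C → rt) at the cation-stabilised benzylic carbon should give rac-2-hydroxy-1-{4-methoxy-3-(methoxymethoxy)-5-(2-methylbut-3-en-2-yl)-2-[(triisopropylsilyl)oxy]phenyl}ethyl acetate F6.
- Mitsunobu etherification of the primary alcohol of F6 with phenol 11 (PPh3, DIAD, THF, 0 °C) should give 13 directly.

Step 3. At the temperature of the rearrangement the freed phenol may add to the new alkene, the allyl group may isomerise further (abnormal Claisen pathway), or the MOM ether may be lost. The fallback sets out from 1 and returns at 7, installing the 1,1-dimethylallyl group by cross-coupling.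
- Selective 4-O-methylation of 1 with the catechol masked as its borate (Me2SO4, Na2B4O7, aq NaOH) should give 2,3-dihydroxy-4-methoxybenzaldehyde F7.
- Dianion alkylation as in step 2 (NaH, then MOMCl) should give 2-hydroxy-4-methoxy-3-(methoxymethoxy)benzaldehyde F8.
- Bromination with NBS in MeCN at 0 °C, para to the free phenol, should give 5-bromo-2-hydroxy-4-methoxy-3-(methoxymethoxy)benzaldehyde F9.
- A gamma-selective Suzuki–Miyaura coupling of F9 with 3-methylbut-2-en-1-ylboronic acid pinacol ester (Pd(OAc)2, bulky biarylphosphine ligand chosen for branched selectivity, K3PO4, THF/H2O) should give 7.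

**Further compounds**

F1 | step 10 | 2-(2-{4-methoxy-3-(methoxymethoxy)-5-(2-methylbut-3-en-2-yl)-2-[(triisopropylsilyl)oxy]phenyl}-2-oxoethoxy)-4-(methoxymethoxy)benzaldehyde | C=CC(C)(C)c1cc(C(=O)COc2cc(OCOC)ccc2C=O)c(O[Si](C(C)C)(C(C)C)C(C)C)c(OCOC)c1OC
F2 | step 10 | rac-3-hydroxy-3-{4-methoxy-3-(methoxymethoxy)-5-(2-methylbut-3-en-2-yl)-2-[(triisopropylsilyl)oxy]phenyl}-7-(methoxymethoxy)chroman-4-one | C=CC(C)(C)c1cc(C2(O)COc3cc(OCOC)ccc3C2=O)c(O[Si](C(C)C)(C(C)C)C(C)C)c(OCOC)c1OC
F3 | step 10 | 3-{4-methoxy-3-(methoxymethoxy)-5-(2-methylbut-3-en-2-yl)-2-[(triisopropylsilyl)oxy]phenyl}-7-(methoxymethoxy)-4H-chromen-4-one | C=CC(C)(C)c1cc(-c2coc3cc(OCOC)ccc3c2=O)c(O[Si](C(C)C)(C(C)C)C(C)C)c(OCOC)c1OC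
F4 | step 10 | (3R,4R)-3-{4-methoxy-3-(methoxymethoxy)-5-(2-methylbut-3-en-2-yl)-2-[(triisopropylsilyl)oxy]phenyl}-7-(methoxymethoxy)chroman-4-ol | C=CC(C)(C)c1cc([C@@H]2COc3cc(OCOC)ccc3[C@@H]2O)c(O[Si](C(C)C)(C(C)C)C(C)C)c(OCOC)c1OC
F5 | step 10 | (3R)-3-{4-methoxy-3-(methoxymethoxy)-5-(2-methylbut-3-en-2-yl)-2-[(triisopropylsilyl)oxy]phenyl}-7-(methoxymethoxy)chroman-4-one | C=CC(C)(C)c1cc([C@@H]2COc3cc(OCOC)ccc3C2=O)c(O[Si](C(C)C)(C(C)C)C(C)C)c(OCOC)c1OC
F6 | step 8 | rac-2-hydroxy-1-{4-methoxy-3-(methoxymethoxy)-5-(2-methylbut-3-en-2-yl)-2-[(triisopropylsilyl)oxy]phenyl}ethyl acetate | C=CC(C)(C)c1cc(C(OC(C)=O)CO)c(O[Si](C(C)C)(C(C)C)C(C)C)c(OCOC)c1OC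
F7 | step 3 | 2,3-dihydroxy-4-methoxybenzaldehyde | O=Cc1ccc(OC)c(O)c1O
F8 | step 3 | 2-hydroxy-4-methoxy-3-(methoxymethoxy)benzaldehyde | O=Cc1ccc(OC)c(OCOC)c1O
F9 | step 3 | 5-bromo-2-hydroxy-4-methoxy-3-(methoxymethoxy)benzaldehyde | O=Cc1cc(Br)c(OC)c(OCOC)c1O
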